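**Retrosynthetic overview** (rings lettered A to H along the chain in the order of the target SMILES; C, E and G are the pentaoxygenated rings)
1. Each of rings C, E and G comes from one electrophile, 3-bromo-2,6-dimethoxy-1,4-benzoquinone: an aryloxide substitutes the C–Br carbon (inner ether), reduction gives a hydroquinone, and its less hindered OH makes the outer ether.
2. The key step uses this quinone umpolung late, on a tetramer phenol, to forge the tetra-ortho-substituted D–O–E ether that Ullmann coupling handles worst.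
3. Rings D, B, A and F come from (fluoro)benzaldehydes: SNAr makes the ether and Baeyer–Villiger oxidation turns CHO into the next phenol, so no protecting group is removed before the end.
4. Order of ring introduction: D → C → B → A → E → F on the main line; the G–H dimer is made separately and joined at the second fluorine of ring F.
5. Endgame: twofold Baeyer–Villiger oxidation, then one global cleavage of 19 methyl ethers.

Assumption: the target has no stereocentre and no stable axis, so it is achiral and needs no stereocontrol; 1, 3, 6, 14 and 17 are taken as catalogue compounds.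

**Step 1**
Reactants: 1 2,6-dimethoxy-1,4-benzoquinone
Product: 2 3-bromo-2,6-dimethoxy-1,4-benzoquinone
Conditions: Br2 (1.0 equiv), AcOH, rt
Reagents that add atoms: bromine, BrBr
Why: Electrophilic bromination of the methoxy enol-ether C=C of the quinone (bromine attack, then loss of HBr) can only occur at the one type of C–H present, and the first bromine deactivates the ring against a second; no stereocentre is formed.

**Step 2**
Reactants: 3 4-hydroxy-2,6-dimethoxybenzaldehyde; 2 3-bromo-2,6-dimethoxy-1,4-benzoquinone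
Product: 5 4-(3,6-dihydroxy-2,4-dimethoxyphenoxy)-2,6-dimethoxybenzaldehyde, via aryloxyquinone 4 (not isolated)
Conditions: Cs2CO3, MeCN, 0 °C to rt; then Na2S2O4, H2O/EtOAc, rt
Reagents that add atoms: none
Why: Nucleophilic vinylic substitution (addition–elimination) of a haloquinone by a phenoxide, as known for chloranil and 2,3-dichloro-1,4-naphthoquinone, goes at C–Br because bromide loss is the only irreversible exit (attack at a C–OMe carbon just re-expels the better leaving aryloxide), and Na2S2O4 then reduces the quinone to the hydroquinone without touching the hindered aldehyde; no stereocentre is formed.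

**Step 3**
Reactants: 5 4-(3,6-dihydroxy-2,4-dimethoxyphenoxy)-2,6-dimethoxybenzaldehyde; 6 4-fluoro-3,5-dimethoxybenzaldehyde
Product: 8 4-[6-(4-formyl-2,6-dimethoxyphenoxy)-2,3,4-trimethoxyphenoxy]-2,6-dimethoxybenzaldehyde, via monophenol 7 (not isolated)
Conditions: Cs2CO3, DMF, 90 °C, Ar; then MeI, rt
Reagents that add atoms: iodomethane, CI
Why: SNAr on the para-formyl-activated fluoride by the ring C phenoxide that has a free ortho position (the OH flanked by two OMe cannot reach the doubly flanked C–F), followed by Williamson methylation of the remaining hindered phenoxide in the same pot; no stereocentre is formed.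

**Step 4**
Reactants: 8 4-[6-(4-formyl-2,6-dimethoxyphenoxy)-2,3,4-trimethoxyphenoxy]-2,6-dimethoxybenzaldehyde
Product: 10 4-[6-(4-hydroxy-2,6-dimethoxyphenoxy)-2,3,4-trimethoxyphenoxy]-2,6-dimethoxyphenol, via bis-formate 9 (not isolated)
Conditions: mCPBA, CH2Cl2, 0 °C to rt; then K2CO3 (cat.), MeOH, rt
Reagents that add atoms: 3-chloroperbenzoic acid, OOC(=O)c1cccc(Cl)c1
Why: Twofold Baeyer–Villiger (Dakin-type) oxidation, in which the oxygen-rich aryl groups migrate in preference to H, gives aryl formates that shield the new phenols from the peracid until methanolysis; no stereocentre is formed.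

**Step 5**
Reactants: 10 4-[6-(4-hydroxy-2,6-dimethoxyphenoxy)-2,3,4-trimethoxyphenoxy]-2,6-dimethoxyphenol; 6 4-fluoro-3,5-dimethoxybenzaldehyde
Product: 11 4-{4-[2-(4-hydroxy-3,5-dimethoxyphenoxy)-3,4,5-trimethoxyphenoxy]-3,5-dimethoxyphenoxy}-3,5-dimethoxybenzaldehyde
Conditions: 6 (1.05 equiv), Cs2CO3, DMSO, 85 °C
Reagents that add atoms: none
Why: SNAr that is chemoselective for the unhindered ring B phenoxide, because attack of the ring D phenoxide (flanked by two OMe) on the doubly flanked C–F would need a tetra-ortho-substituted transition state; no stereocentre is formed.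

**Step 6**
Reactants: 11 4-{4-[2-(4-hydroxy-3,5-dimethoxyphenoxy)-3,4,5-trimethoxyphenoxy]-3,5-dimethoxyphenoxy}-3,5-dimethoxybenzaldehyde; 2 3-bromo-2,6-dimethoxy-1,4-benzoquinone
Product: 13 pentamer hydroquinone (ring D oxygen of 11 bonded to C-1 of a 3,6-dihydroxy-2,4-dimethoxyphenyl ring E), via aryloxyquinone 12 (not isolated)
Conditions: 2 (1.5 equiv), Cs2CO3, DMF, 0 °C to rt, Ar; then Na2S2O4, H2O/EtOAc, rt
Reagents that add atoms: none
Why: Proposed new method: the 2,6-dimethoxyphenoxide of ring D adds to the C–Br carbon of 2 (conjugate addition to the enone of the non-vinylogous carbonyl) and bromide leaves irreversibly; the electrophilic carbon has a C=O in place of one ortho substituent and needs no metal insertion, so the tetra-ortho-substituted ether should form where arene SNAr or Ullmann coupling stalls, the phenoxide is blocked at both ortho positions and para so only O-attack is possible, and the closest known reaction type is aryloxide substitution on chloranil or 2,3-dichloro-1,4-naphthoquinone followed by Na2S2O4 reduction; no stereocentre is formed.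

**Step 7**
Reactants: 13 pentamer hydroquinone; 14 2,4-difluoro-6-methoxybenzaldehyde
Product: 16 hexamer fluoro dialdehyde (ring E 6-O bonded to a 3-fluoro-4-formyl-5-methoxyphenyl ring F; ring E 3-OMe), via hexamer monophenol 15 (not isolated)
Conditions: 14 (1.1 equiv), K2CO3, DMF, 0 °C to 40 °C, Ar; then MeI, rt
Reagents that add atoms: iodomethane, CI
Why: SNAr at the fluorine para to the formyl group (less hindered than the ortho fluorine) by the ring E phenoxide with a free ortho position, while the K+-chelated phenoxide flanked by two OMe is the poorer nucleophile and is capped afterwards by Williamson methylation; no stereocentre is formed.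

**Step 8**
Reactants: 17 3,4,5-trimethoxyphenol; 2 3-bromo-2,6-dimethoxy-1,4-benzoquinone
Product: 19 2,6-dimethoxy-3-(3,4,5-trimethoxyphenoxy)benzene-1,4-diol, via aryloxyquinone 18 (not isolated)
Conditions: Cs2CO3, MeCN, 0 °C to rt; then Na2S2O4, H2O/EtOAc, rt
Reagents that add atoms: none
Why: The same nucleophilic vinylic substitution as in step 2, run in a dipolar aprotic solvent with Cs+ so that the ambident electron-rich phenoxide reacts at oxygen, then quinone reduction; no stereocentre is formed.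

**Step 9**
Reactants: 16 hexamer fluoro dialdehyde; 19 2,6-dimethoxy-3-(3,4,5-trimethoxyphenoxy)benzene-1,4-diol
Product: 21 octamer dialdehyde (ring F fluorine replaced by a 3,4,5-trimethoxy-2-(3,4,5-trimethoxyphenoxy)phenoxy group; CHO on rings A and F), via octamer monophenol 20 (not isolated)
Conditions: 19 (1.2 equiv), Cs2CO3, DMF, 90 °C, Ar; then MeI, rt
Reagents that add atoms: iodomethane, CI
Why: Convergent SNAr at the remaining fluorine, now activated by the ortho formyl group, by the less hindered phenoxide of 19 (fluoride leaves far faster than the para aryloxy group), then Williamson capping of the flanked phenol; no stereocentre is formed.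

**Step 10**
Reactants: 21 octamer dialdehyde
Product: 23 octamer diphenol (both CHO of 21 replaced by OH; the nonadeca-O-methyl ether of the target), via bis-formate 22 (not isolated)
Conditions: mCPBA, CH2Cl2, 0 °C to rt; then K2CO3 (cat.), MeOH, rt
Reagents that add atoms: 3-chloroperbenzoic acid, OOC(=O)c1cccc(Cl)c1
Why: Twofold Baeyer–Villiger oxidation and formate methanolysis as in step 4 turn both formyl groups, each on a ring with ortho or para oxygen donors, into the last two phenolic oxygens; no stereocentre is formed.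

**Step 11**
Reactants: 23 octamer diphenol
Product: 24 CNP0309601.0 (target)
Conditions: BBr3 (excess), CH2Cl2, -78 °C to rt; then H2O, Ar; reversed-phase purification
Reagents that add atoms: none
Why: Lewis-acid ether cleavage, in which bromide attacks the O-methyl carbon of each boron-complexed ether by SN2, removes all 19 methyl groups and cannot cleave the diaryl ether links, giving the achiral target.

**Compound list**
1 | 2,6-dimethoxy-1,4-benzoquinone | COC1=CC(=O)C=C(OC)C1=O | starting material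
2 | 3-bromo-2,6-dimethoxy-1,4-benzoquinone | COC1=CC(=O)C(Br)=C(OC)C1=O | intermediate
3 | 4-hydroxy-2,6-dimethoxybenzaldehyde | COc1cc(O)cc(OC)c1C=O | starting material
4 | 4-[(2,4-dimethoxy-3,6-dioxocyclohexa-1,4-dien-1-yl)oxy]-2,6-dimethoxybenzaldehyde | COc1cc(OC2=C(OC)C(=O)C(OC)=CC2=O)cc(OC)c1C=O | intermediate
5 | 4-(3,6-dihydroxy-2,4-dimethoxyphenoxy)-2,6-dimethoxybenzaldehyde | COc1cc(Oc2c(OC)c(O)c(OC)cc2O)cc(OC)c1C=O | intermediate
6 | 4-fluoro-3,5-dimethoxybenzaldehyde | COc1cc(C=O)cc(OC)c1F | starting material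
7 | 4-[6-(4-formyl-2,6-dimethoxyphenoxy)-3-hydroxy-2,4-dimethoxyphenoxy]-2,6-dimethoxybenzaldehyde | COc1cc(Oc2c(OC)c(O)c(OC)cc2Oc2c(OC)cc(C=O)cc2OC)cc(OC)c1C=O | intermediate
8 | 4-[6-(4-formyl-2,6-dimethoxyphenoxy)-2,3,4-trimethoxyphenoxy]-2,6-dimethoxybenzaldehyde | COc1cc(Oc2c(OC)c(OC)c(OC)cc2Oc2c(OC)cc(C=O)cc2OC)cc(OC)c1C=O | intermediate
9 | 4-[6-(4-formyloxy-2,6-dimethoxyphenoxy)-2,3,4-trimethoxyphenoxy]-2,6-dimethoxyphenyl formate | COc1cc(Oc2c(OC)c(OC)c(OC)cc2Oc2c(OC)cc(OC=O)cc2OC)cc(OC)c1OC=O | intermediate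
10 | 4-[6-(4-hydroxy-2,6-dimethoxyphenoxy)-2,3,4-trimethoxyphenoxy]-2,6-dimethoxyphenol | COc1cc(Oc2c(OC)c(OC)c(OC)cc2Oc2c(OC)cc(O)cc2OC)cc(OC)c1O | intermediate
11 | 4-{4-[2-(4-hydroxy-3,5-dimethoxyphenoxy)-3,4,5-trimethoxyphenoxy]-3,5-dimethoxyphenoxy}-3,5-dimethoxybenzaldehyde (tetramer A–D) | COc1cc(Oc2c(OC)c(OC)c(OC)cc2Oc2c(OC)cc(Oc3c(OC)cc(C=O)cc3OC)cc2OC)cc(OC)c1O | intermediate
12 | pentamer quinone: ring D oxygen of 11 bonded to C-3 of a 2,6-dimethoxy-1,4-benzoquinone | COc1cc(Oc2c(OC)c(OC)c(OC)cc2Oc2c(OC)cc(Oc3c(OC)cc(C=O)cc3OC)cc2OC)cc(OC)c1OC4=C(OC)C(=O)C(OC)=CC4=O | intermediate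
13 | pentamer hydroquinone: ring D oxygen of 11 bonded to C-1 of a 3,6-dihydroxy-2,4-dimethoxyphenyl ring E | COc1cc(Oc2c(OC)c(OC)c(OC)cc2Oc2c(OC)cc(Oc3c(OC)cc(C=O)cc3OC)cc2OC)cc(OC)c1Oc4c(OC)c(O)c(OC)cc4O | intermediate
14 | 2,4-difluoro-6-methoxybenzaldehyde | COc1cc(F)cc(F)c1C=O | starting material
15 | hexamer monophenol: 13 with the ring E 6-OH arylated by 3-fluoro-4-formyl-5-methoxyphenyl (ring F); ring E 3-OH free | COc1cc(Oc2c(OC)c(OC)c(OC)cc2Oc2c(OC)cc(Oc3c(OC)cc(C=O)cc3OC)cc2OC)cc(OC)c1Oc4c(OC)c(O)c(OC)cc4Oc5cc(F)c(C=O)c(OC)c5 | intermediate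
16 | hexamer fluoro dialdehyde: 15 with the ring E 3-OH methylated | COc1cc(Oc2c(OC)c(OC)c(OC)cc2Oc2c(OC)cc(Oc3c(OC)cc(C=O)cc3OC)cc2OC)cc(OC)c1Oc4c(OC)c(OC)c(OC)cc4Oc5cc(F)c(C=O)c(OC)c5 | intermediate
17 | 3,4,5-trimethoxyphenol | COc1cc(O)cc(OC)c1OC | starting material
18 | 2,6-dimethoxy-3-(3,4,5-trimethoxyphenoxy)-1,4-benzoquinone | COc1cc(OC2=C(OC)C(=O)C(OC)=CC2=O)cc(OC)c1OC | intermediate
19 | 2,6-dimethoxy-3-(3,4,5-trimethoxyphenoxy)benzene-1,4-diol | COc1cc(Oc2c(OC)c(O)c(OC)cc2O)cc(OC)c1OC | intermediate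
20 | octamer monophenol: 16 with the ring F fluorine replaced by the 4-oxygen of 19 (the OH next to its aryloxy group); other ring G OH free | COc1cc(Oc2c(OC)c(OC)c(OC)cc2Oc2c(OC)cc(Oc3c(OC)cc(C=O)cc3OC)cc2OC)cc(OC)c1Oc4c(OC)c(OC)c(OC)cc4Oc5cc(Oc6cc(OC)c(O)c(OC)c6Oc7cc(OC)c(OC)c(OC)c7)c(C=O)c(OC)c5 | intermediate
21 | octamer dialdehyde: 20 with the ring G OH methylated (CHO on rings A and F; 19 OMe) | COc1cc(Oc2c(OC)c(OC)c(OC)cc2Oc2c(OC)cc(Oc3c(OC)cc(C=O)cc3OC)cc2OC)cc(OC)c1Oc4c(OC)c(OC)c(OC)cc4Oc5cc(Oc6cc(OC)c(OC)c(OC)c6Oc7cc(OC)c(OC)c(OC)c7)c(C=O)c(OC)c5 | intermediate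
22 | octamer bis-formate: both CHO of 21 replaced by OCHO | COc1cc(Oc2c(OC)c(OC)c(OC)cc2Oc2c(OC)cc(Oc3c(OC)cc(OC=O)cc3OC)cc2OC)cc(OC)c1Oc4c(OC)c(OC)c(OC)cc4Oc5cc(Oc6cc(OC)c(OC)c(OC)c6Oc7cc(OC)c(OC)c(OC)c7)c(OC=O)c(OC)c5 | intermediate
23 | octamer diphenol: both CHO of 21 replaced by OH (nonadeca-O-methyl ether of 24) | COc1cc(Oc2c(OC)c(OC)c(OC)cc2Oc2c(OC)cc(Oc3c(OC)cc(O)cc3OC)cc2OC)cc(OC)c1Oc4c(OC)c(OC)c(OC)cc4Oc5cc(Oc6cc(OC)c(OC)c(OC)c6Oc7cc(OC)c(OC)c(OC)c7)c(O)c(OC)c5 | intermediate
24 | CNP0309601.0 (achiral) | Oc1cc(O)c(Oc2cc(O)c(Oc3cc(O)c(O)c(O)c3Oc3cc(O)c(Oc4c(Oc5cc(O)c(O)c(Oc6cc(O)c(O)c(O)c6Oc6cc(O)c(O)c(O)c6)c5)cc(O)c(O)c4O)c(O)c3)c(O)c2)c(O)c1 | target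

**Totals**
Total step count: 11. Longest linear sequence: 10 (steps 1 to 7, then 9 to 11).

**Three steps most likely to fail**

Step 6 is the riskiest. The hindered, electron-rich phenoxide of 11 may fail to reach the C–Br carbon, or may transfer an electron to the quinone instead. The fallback sets out from 11 and comes back at 16, replacing the quinone by an ortho-formyl-activated fluoroarene and a Baeyer–Villiger oxidation. The formyl group of 11 is masked with ethylene glycol (cat. TsOH, toluene, reflux) to give the tetramer dioxolane phenol F1. SNAr of its phenoxide on 2-fluoro-3,4,5-trimethoxybenzaldehyde F2 (Cs2CO3, DMSO, 120 °C) gives the pentamer aldehyde F3. mCPBA in Na2HPO4-buffered CH2Cl2 gives the pentamer formate F4, and K2CO3/MeOH gives the pentamer phenol F5, whose ring E already carries OMe where step 7 would cap. SNAr of F5 on 14 (K2CO3, DMF) gives the hexamer dioxolane F6, and aqueous HCl/THF unmasks the aldehyde to give 16.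

Step 7 needs two selectivities at once on a late intermediate: which ring E hydroxyl reacts, and which fluorine of 14 is displaced. The fallback sets out from 13 and comes back at 16 by fixing the hydroxyl choice before the coupling. TBSCl/imidazole (DMF, 0 °C) silylates only the OH with a free ortho position, giving the pentamer silyl ether F7. MeI/K2CO3 in acetone methylates the flanked OH, giving the pentamer methyl silyl ether F8. CsF in DMF at rt with 14 then triggers a desilylative SNAr, in which the freed phenoxide attacks the para fluorine and the released fluoride carries the chain, giving 16.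

Step 9 is the fragment union; hydroquinone 19 can react through either OH, and hot phenoxide can exchange the aryloxy groups on ring F. The fallback sets out from 17 and comes back at 21 by making the nucleophile a single phenol. SNAr of 17 on F2 (Cs2CO3, DMSO, 110 °C) gives 3,4,5-trimethoxy-2-(3,4,5-trimethoxyphenoxy)benzaldehyde F9. mCPBA gives 3,4,5-trimethoxy-2-(3,4,5-trimethoxyphenoxy)phenyl formate F10, and K2CO3/MeOH gives 3,4,5-trimethoxy-2-(3,4,5-trimethoxyphenoxy)phenol F11. SNAr of F11 on 16 (1.0 equiv, Cs2CO3, DMF, 90 °C) gives 21 directly, with no capping.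

**Further compounds**
F1 | step 6 | tetramer dioxolane phenol (11 with CHO as 1,3-dioxolan-2-yl) | COc1cc(Oc2c(OC)c(OC)c(OC)cc2Oc2c(OC)cc(Oc3c(OC)cc(C8OCCO8)cc3OC)cc2OC)cc(OC)c1O
F2 | step 6 | 2-fluoro-3,4,5-trimethoxybenzaldehyde | COc1cc(C=O)c(F)c(OC)c1OC
F3 | step 6 | pentamer aldehyde (ring D oxygen of F1 bonded to C-2 of 3,4,5-trimethoxybenzaldehyde) | COc1cc(Oc2c(OC)c(OC)c(OC)cc2Oc2c(OC)cc(Oc3c(OC)cc(C8OCCO8)cc3OC)cc2OC)cc(OC)c1Oc4c(OC)c(OC)c(OC)cc4C=O
F4 | step 6 | pentamer formate (CHO of F3 replaced by OCHO) | COc1cc(Oc2c(OC)c(OC)c(OC)cc2Oc2c(OC)cc(Oc3c(OC)cc(C8OCCO8)cc3OC)cc2OC)cc(OC)c1Oc4c(OC)c(OC)c(OC)cc4OC=O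
F5 | step 6 | pentamer phenol (CHO of F3 replaced by OH) | COc1cc(Oc2c(OC)c(OC)c(OC)cc2Oc2c(OC)cc(Oc3c(OC)cc(C8OCCO8)cc3OC)cc2OC)cc(OC)c1Oc4c(OC)c(OC)c(OC)cc4O
F6 | step 6 | hexamer dioxolane (16 with the ring A CHO as 1,3-dioxolan-2-yl) | COc1cc(Oc2c(OC)c(OC)c(OC)cc2Oc2c(OC)cc(Oc3c(OC)cc(C8OCCO8)cc3OC)cc2OC)cc(OC)c1Oc4c(OC)c(OC)c(OC)cc4Oc5cc(F)c(C=O)c(OC)c5
F7 | step 7 | pentamer silyl ether (13 with the ring E 6-OH as OTBS; 3-OH free) | COc1cc(Oc2c(OC)c(OC)c(OC)cc2Oc2c(OC)cc(Oc3c(OC)cc(C=O)cc3OC)cc2OC)cc(OC)c1Oc4c(OC)c(O)c(OC)cc4O[Si](C)(C)C(C)(C)C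
F8 | step 7 | pentamer methyl silyl ether (F7 with the ring E 3-OH methylated) | COc1cc(Oc2c(OC)c(OC)c(OC)cc2Oc2c(OC)cc(Oc3c(OC)cc(C=O)cc3OC)cc2OC)cc(OC)c1Oc4c(OC)c(OC)c(OC)cc4O[Si](C)(C)C(C)(C)C
F9 | step 9 | 3,4,5-trimethoxy-2-(3,4,5-trimethoxyphenoxy)benzaldehyde | COc1cc(Oc2c(OC)c(OC)c(OC)cc2C=O)cc(OC)c1OC
F10 | step 9 | 3,4,5-trimethoxy-2-(3,4,5-trimethoxyphenoxy)phenyl formate | COc1cc(Oc2c(OC)c(OC)c(OC)cc2OC=O)cc(OC)c1OC
F11 | step 9 | 3,4,5-trimethoxy-2-(3,4,5-trimethoxyphenoxy)phenol | COc1cc(Oc2c(OC)c(OC)c(OC)cc2O)cc(OC)c1OC
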